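**Strategy.** The cyclopentanone (C8–C12, prostaglandin numbering) is disconnected at C8–C12. Its precursor is a seven-membered allylic β-keto lactone (an oxepane-2,4-dione) in which the lactone oxygen sits on C12, next to the C13=C14 alkene, and the lactone carbonyl hangs on C8. Pd(0) ionises the allylic C12–O bond, CO2 is lost and the C8 enolate closes onto C12 with overall retention. This 7→5 ring contraction exploits the allylic position of C12 and the C9 ketone flanking C8. C11 comes from (R)-3-hydroxybutyrolactone, C12 from a Felkin–Anh alkenyl addition, and the 13-membered lactone from Z-selective ring-closing metathesis at C5=C6.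

Key step: step 8

Remark: positions are named with prostaglandin numbering (C1–C20). C8 is epimerisable next to the C9 carbonyl and is carried as a mixture in 13–17 until it settles trans in 18.

**Step 1**
Reactants: 1 (4R)-4-hydroxyoxolan-2-one [(R)-3-hydroxy-γ-butyrolactone]
Product: 2 (4R)-4-(tert-butyldimethylsilyloxy)oxolan-2-one
Conditions: TBSCl, imidazole, DMF, 0 °C→rt
Reagents that add atoms: tert-butyldimethylsilyl chloride, C[Si](C)(Cl)C(C)(C)C
Why: Imidazole-mediated silylation of the secondary alcohol protects the future C11 oxygen and leaves the chiral-pool stereocentre untouched.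

**Step 2**
Reactants: 2 (4R)-4-(tert-butyldimethylsilyloxy)oxolan-2-one
Product: 3 (3R)-3-(tert-butyldimethylsilyloxy)-4-hydroxy-N-methoxy-N-methylbutanamide
Conditions: MeNH(OMe)·HCl, AlMe3, CH2Cl2, 0 °C→rt; aqueous work-up
Reagents that add atoms: N,O-dimethylhydroxylamine hydrochloride, CNOC.Cl
Why: Aluminium-amide aminolysis of the lactone (Weinreb amide formation) should open the ring, turning C9 into an acyl donor and freeing the primary hydroxyl at the future C12.

**Step 3**
Reactants: 3 (3R)-3-(tert-butyldimethylsilyloxy)-4-hydroxy-N-methoxy-N-methylbutanamide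
Product: 4 (3R)-3-(tert-butyldimethylsilyloxy)-N-methoxy-N-methyl-4-oxobutanamide
Conditions: Dess–Martin periodinane, CH2Cl2, 0 °C→rt; used at once
Reagents that add atoms: none
Why: Dess–Martin oxidation of the primary alcohol under near-neutral conditions should give the α-silyloxy aldehyde without epimerisation at C11.

**Step 4**
Reactants: 5 (S)-oct-1-yn-3-ol
Product: 6 (3S)-3-(triethylsilyloxy)oct-1-yne
Conditions: TESCl, imidazole, CH2Cl2, 0 °C
Reagents that add atoms: triethylsilyl chloride, CC[Si](Cl)(CC)CC
Why: Silylation gives a C15 ether that tolerates organolithium and enolate chemistry and can later be cleaved in the presence of the TBS ether.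

**Step 5**
Reactants: 6 (3S)-3-(triethylsilyloxy)oct-1-yne
Product: 8 (1E,3S)-1-iodo-3-(triethylsilyloxy)oct-1-ene, via alkenylzirconocene chloride 7 (not isolated)
Conditions: Cp2Zr(H)Cl, THF, rt; then I2, 0 °C
Reagents that add atoms: iodine, II
Why: syn-Hydrozirconation places zirconium at the alkyne terminus and iodinolysis proceeds with retention, which fixes the E geometry of the future C13=C14 alkene.

**Step 6**
Reactants: 8 (1E,3S)-1-iodo-3-(triethylsilyloxy)oct-1-ene; 4 (3R)-3-(tert-butyldimethylsilyloxy)-N-methoxy-N-methyl-4-oxobutanamide; 9 pent-4-enoyl chloride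
Product: 12 (3R,4S,5E,7S)-3-(tert-butyldimethylsilyloxy)-1-[methoxy(methyl)amino]-1-oxo-7-(triethylsilyloxy)dodec-5-en-4-yl pent-4-enoate, via alkenyllithium 10 (not isolated), via lithium alkoxide 11 (not isolated)
Conditions: t-BuLi (2 equiv per 8), Et2O, −78 °C; then 4, −78 °C; then 9, −78→−20 °C; minor C12 epimer removed by chromatography
Reagents that add atoms: none
Why: Iodine–lithium exchange and Felkin–Anh 1,2-addition to the α-silyloxy aldehyde (faster than attack on the Weinreb amide at −78 °C) should set C12 anti to the C11 silyl ether, and acylation of the alkoxide in the flask brings in C8 with its allyl group while blocking lactonisation and silyl migration.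

**Step 7**
Reactants: 12 (3R,4S,5E,7S)-3-(tert-butyldimethylsilyloxy)-1-[methoxy(methyl)amino]-1-oxo-7-(triethylsilyloxy)dodec-5-en-4-yl pent-4-enoate
Product: 15 (6R,7S)-3-allyl-6-(tert-butyldimethylsilyloxy)-7-[(1E,3S)-3-(triethylsilyloxy)oct-1-enyl]oxepane-2,4-dione (C3 epimers), via lithium ester enolate 13 (not isolated), via tetrahedral lithium adduct 14 (not isolated)
Conditions: LiHMDS (2.2 equiv), THF, high dilution, −78→−40 °C; AcOH quench
Reagents that add atoms: none
Why: In this Dieckmann-type intramolecular Claisen acylation the ester enolate (the ester CH2 is more acidic than the amide CH2) attacks the Weinreb amide, whose stable tetrahedral chelate prevents further reaction and collapses on quench to the seven-membered β-keto lactone.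

**Step 8**
Reactants: 15 (6R,7S)-3-allyl-6-(tert-butyldimethylsilyloxy)-7-[(1E,3S)-3-(triethylsilyloxy)oct-1-enyl]oxepane-2,4-dione
Product: 18 (2R,3R,4R)-2-allyl-4-(tert-butyldimethylsilyloxy)-3-[(1E,3S)-3-(triethylsilyloxy)oct-1-enyl]cyclopentan-1-one, via π-allylpalladium carboxylate 16 (not isolated), via π-allylpalladium enolate 17 (not isolated)
Conditions: Pd(PPh3)4 (5 mol %), THF (0.02 M), 25→50 °C
Reagents that add atoms: none
Why: Pd(0) ionises the allylic lactone C12–O bond with inversion to give the syn,syn π-allylpalladium β-keto carboxylate 16, which loses CO2 to the tethered C8 enolate 17; the enolate attacks the proximal allyl terminus C12 anti to palladium, so the lactone contracts by two atoms (ring O and C=O leave as CO2) to the cyclopentanone. The closest known reaction type is the palladium-catalysed decarboxylative allylation of allyl β-keto esters (Tsuji–Trost/Carroll type), here in intramolecular form. The five-membered ring closes by 5-exo attack of C8 on C12 of the π-allyl unit, whereas attack at the distal terminus C14 would give a seven-membered ketone and is disfavoured by ring size and by the substituent at C15. C12 is set by double inversion (net retention of the lactone C–O configuration, 12S in 15 becoming 12R in 18), C8 ends trans to the C12 chain by thermodynamic control next to the ketone, and the syn π-allyl geometry returns the E-alkene. The step needs C- over O-alkylation and C–C bond formation faster than β-hydride loss or protonation; the soft tethered enolate, the five-membered transition state and the absence of any other allylic leaving group (C11 and C15 carry silyl ethers) should secure this.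

**Step 9**
Reactants: 18 (2R,3R,4R)-2-allyl-4-(tert-butyldimethylsilyloxy)-3-[(1E,3S)-3-(triethylsilyloxy)oct-1-enyl]cyclopentan-1-one
Product: 19 (2R,3R,4R)-2-allyl-4-(tert-butyldimethylsilyloxy)-3-[(1E,3S)-3-hydroxyoct-1-enyl]cyclopentan-1-one
Conditions: AcOH/THF/H2O (3:1:1), rt
Reagents that add atoms: none
Why: Mild acidic hydrolysis should cleave the more labile TES ether at C15 while the secondary TBS ether and the β-silyloxy ketone survive.

**Step 10**
Reactants: 19 (2R,3R,4R)-2-allyl-4-(tert-butyldimethylsilyloxy)-3-[(1E,3S)-3-hydroxyoct-1-enyl]cyclopentan-1-one; 20 hex-5-enoic acid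
Product: 21 (1E,3S)-1-[(1R,2R,5R)-2-allyl-5-(tert-butyldimethylsilyloxy)-3-oxocyclopentyl]oct-1-en-3-yl hex-5-enoate
Conditions: DIC, DMAP (cat.), CH2Cl2, 0 °C→rt
Reagents that add atoms: none
Why: Steglich esterification acylates the allylic C15 alcohol with retention of configuration and installs C1–C6 of the upper chain.

**Step 11**
Reactants: 21 (1E,3S)-1-[(1R,2R,5R)-2-allyl-5-(tert-butyldimethylsilyloxy)-3-oxocyclopentyl]oct-1-en-3-yl hex-5-enoate
Product: 22 11-O-(tert-butyldimethylsilyl)prostaglandin E2 1,15-lactone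
Conditions: cyclometalated ruthenium (nitrato) Z-selective metathesis catalyst (7.5 mol %), ClCH2CH2Cl (3 mM), 60 °C, static vacuum
Reagents that add atoms: none
Why: Z-selective ring-closing metathesis of the two terminal alkenes should close the 13-membered lactone at C5=C6 with kinetic Z control, the catalyst leaving the internal E-alkene C13=C14 untouched.

**Step 12**
Reactants: 22 11-O-(tert-butyldimethylsilyl)prostaglandin E2 1,15-lactone
Product: 23 prostaglandin E2 1,15-lactone
Conditions: HF·pyridine, pyridine, MeCN, 0 °C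
Reagents that add atoms: none
Why: Buffered HF desilylation should free the C11 hydroxyl under conditions that avoid β-elimination from the C9 ketone and leave the allylic lactone intact.

**Step 13**
Reactants: 23 prostaglandin E2 1,15-lactone
Product: 24 prostaglandin E2 1,15-lactone 11-acetate (target)
Conditions: Ac2O, pyridine, 0 °C, short reaction time
Reagents that add atoms: acetic anhydride, CC(=O)OC(C)=O
Why: O-Acetylation of the secondary C11 alcohol with acetic anhydride/pyridine at low temperature should outrun elimination to the enone and touches no stereocentre.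

**Compound list**

1 | (4R)-4-hydroxyoxolan-2-one [(R)-3-hydroxy-γ-butyrolactone] | O=C1C[C@@H](O)CO1 | starting material
2 | (4R)-4-(tert-butyldimethylsilyloxy)oxolan-2-one | O=C1C[C@@H](O[Si](C)(C)C(C)(C)C)CO1 | intermediate
3 | (3R)-3-(tert-butyldimethylsilyloxy)-4-hydroxy-N-methoxy-N-methylbutanamide | CON(C)C(=O)C[C@@H](O[Si](C)(C)C(C)(C)C)CO | intermediate
4 | (3R)-3-(tert-butyldimethylsilyloxy)-N-methoxy-N-methyl-4-oxobutanamide | CON(C)C(=O)C[C@@H](O[Si](C)(C)C(C)(C)C)C=O | intermediate
5 | (S)-oct-1-yn-3-ol | CCCCC[C@H](O)C#C | starting material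
6 | (3S)-3-(triethylsilyloxy)oct-1-yne | CCCCC[C@H](O[Si](CC)(CC)CC)C#C | intermediate
7 | chlorobis(cyclopentadienyl)[(1E,3S)-3-(triethylsilyloxy)oct-1-enyl]zirconium (not isolated; Cp rings drawn η1) | CCCCC[C@H](O[Si](CC)(CC)CC)/C=C/[Zr](Cl)(C1C=CC=C1)C1C=CC=C1 | intermediate
8 | (1E,3S)-1-iodo-3-(triethylsilyloxy)oct-1-ene | CCCCC[C@H](O[Si](CC)(CC)CC)/C=C/I | intermediate
9 | pent-4-enoyl chloride | C=CCCC(=O)Cl | starting material
10 | [(1E,3S)-3-(triethylsilyloxy)oct-1-enyl]lithium (not isolated) | CCCCC[C@H](O[Si](CC)(CC)CC)/C=C/[Li] | intermediate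
11 | lithium (3R,4S,5E,7S)-3-(tert-butyldimethylsilyloxy)-1-[methoxy(methyl)amino]-1-oxo-7-(triethylsilyloxy)dodec-5-en-4-olate (not isolated) | CON(C)C(=O)C[C@@H](O[Si](C)(C)C(C)(C)C)[C@@H]([O-])/C=C/[C@@H](O[Si](CC)(CC)CC)CCCCC.[Li+] | intermediate
12 | (3R,4S,5E,7S)-3-(tert-butyldimethylsilyloxy)-1-[methoxy(methyl)amino]-1-oxo-7-(triethylsilyloxy)dodec-5-en-4-yl pent-4-enoate | CON(C)C(=O)C[C@@H](O[Si](C)(C)C(C)(C)C)[C@@H](OC(=O)CCC=C)/C=C/[C@@H](O[Si](CC)(CC)CC)CCCCC | intermediate
13 | lithium enolate of the pent-4-enoate ester of 12 (not isolated) | CON(C)C(=O)C[C@@H](O[Si](C)(C)C(C)(C)C)[C@@H](OC([O-])=CCC=C)/C=C/[C@@H](O[Si](CC)(CC)CC)CCCCC.[Li+] | intermediate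
14 | lithium alkoxide of the cyclised tetrahedral adduct at C9: 3-allyl-4-[methoxy(methyl)amino]-4-oxido-oxepan-2-one with C11, C12 and C15 as in 12 (not isolated) | C=CCC1C([O-])(N(C)OC)C[C@@H](O[Si](C)(C)C(C)(C)C)[C@H](/C=C/[C@@H](O[Si](CC)(CC)CC)CCCCC)OC1=O.[Li+] | intermediate
15 | (6R,7S)-3-allyl-6-(tert-butyldimethylsilyloxy)-7-[(1E,3S)-3-(triethylsilyloxy)oct-1-enyl]oxepane-2,4-dione (C3 epimers) | C=CCC1C(=O)C[C@@H](O[Si](C)(C)C(C)(C)C)[C@H](/C=C/[C@@H](O[Si](CC)(CC)CC)CCCCC)OC1=O | intermediate
16 | π-allylpalladium β-keto carboxylate zwitterion (not isolated; drawn η1 at C14, phosphines omitted) | C=CCC(C(=O)[O-])C(=O)C[C@@H](O[Si](C)(C)C(C)(C)C)C=CC([Pd+])[C@@H](O[Si](CC)(CC)CC)CCCCC | intermediate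
17 | π-allylpalladium ketone enolate zwitterion (not isolated; drawn η1 at C14, phosphines omitted) | C=CCC=C([O-])C[C@@H](O[Si](C)(C)C(C)(C)C)C=CC([Pd+])[C@@H](O[Si](CC)(CC)CC)CCCCC | intermediate
18 | (2R,3R,4R)-2-allyl-4-(tert-butyldimethylsilyloxy)-3-[(1E,3S)-3-(triethylsilyloxy)oct-1-enyl]cyclopentan-1-one | CCCCC[C@H](O[Si](CC)(CC)CC)/C=C/[C@H]1[C@H](O[Si](C)(C)C(C)(C)C)CC(=O)[C@@H]1CC=C | intermediate
19 | (2R,3R,4R)-2-allyl-4-(tert-butyldimethylsilyloxy)-3-[(1E,3S)-3-hydroxyoct-1-enyl]cyclopentan-1-one | CCCCC[C@H](O)/C=C/[C@H]1[C@H](O[Si](C)(C)C(C)(C)C)CC(=O)[C@@H]1CC=C | intermediate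
20 | hex-5-enoic acid | C=CCCCC(=O)O | starting material
21 | (1E,3S)-1-[(1R,2R,5R)-2-allyl-5-(tert-butyldimethylsilyloxy)-3-oxocyclopentyl]oct-1-en-3-yl hex-5-enoate | CCCCC[C@H](OC(=O)CCCC=C)/C=C/[C@H]1[C@H](O[Si](C)(C)C(C)(C)C)CC(=O)[C@@H]1CC=C | intermediate
22 | 11-O-(tert-butyldimethylsilyl)prostaglandin E2 1,15-lactone | CCCCC[C@H]1/C=C/[C@H]2[C@H](O[Si](C)(C)C(C)(C)C)CC(=O)[C@@H]2C/C=C\CCCC(=O)O1 | intermediate
23 | prostaglandin E2 1,15-lactone | CCCCC[C@H]1/C=C/[C@H]2[C@H](O)CC(=O)[C@@H]2C/C=C\CCCC(=O)O1 | intermediate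
24 | prostaglandin E2 1,15-lactone 11-acetate | CCCCC[C@H]1/C=C/[C@H]2[C@H](OC(C)=O)CC(=O)[C@@H]2C/C=C\CCCC(=O)O1 | target

**Step count.** 13 steps in total. The longest linear sequence is 11 steps (1 → 24 through steps 1–3 and 6–13); the side branch from 5 (steps 4 and 5) joins at step 6.

**Steps most likely to fail**

1. Step 8 (key step). After ionisation, the enolate/π-allyl pair may collapse by proton transfer or β-hydride loss to open-chain dienes before the C–C bond forms, or close at the distal allyl terminus. Fallback, from 15 back to 18: the order of events is reversed so that the ring still contracts but the nucleophile is the doubly stabilised β-keto lactone enolate. Lactone 15 is deprotonated with NaH and treated with Pd(PPh3)4/dppe in THF at 0 °C in a classical Tsuji–Trost alkylation. C8 then attacks C12 while the carboxylate is retained, and acidification should give (2R,3R)-1-allyl-3-(tert-butyldimethylsilyloxy)-5-oxo-2-[(1E,3S)-3-(triethylsilyloxy)oct-1-enyl]cyclopentane-1-carboxylic acid F1. Gentle warming of F1 in toluene effects the separate thermal decarboxylation and returns the route at 18.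

2. Step 7. Deprotonation next to the amide carbonyl with loss of the C11 silanolate, or intermolecular condensation outrunning the seven-membered ring closure, would erode the Dieckmann step. Fallback, from 4 and 8 back to 15: the C8–C9 bond is made intermolecularly and the ring is closed through an acylketene. Alkenyllithium 10 is added to 4 as in step 6 but the alkoxide 11 is not acylated; on warming and mild acid work-up it should close onto the amide to give (4R,5S)-4-(tert-butyldimethylsilyloxy)-5-[(1E,3S)-3-(triethylsilyloxy)oct-1-enyl]oxolan-2-one F2. Claisen condensation of F2 with the lithium enolate of commercial tert-butyl pent-4-enoate (LDA, THF, −78 °C) gives tert-butyl (5R,6S,7E,9S)-2-allyl-5-(tert-butyldimethylsilyloxy)-6-hydroxy-3-oxo-9-(triethylsilyloxy)tetradec-7-enoate F3, in equilibrium with its lactol. Heating F3 in toluene at 110 °C under high dilution expels tert-butanol to the acylketene (5R,6S,7E,9S)-2-allyl-5-(tert-butyldimethylsilyloxy)-6-hydroxy-9-(triethylsilyloxy)tetradeca-1,7-diene-1,3-dione F4 (not isolated), which the C12 hydroxyl traps to give 15.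

3. Step 11. Intermolecular metathesis (oligomerisation) may outcompete closure of the 13-membered ring, and secondary metathesis of the product may erode the Z geometry. Fallback, from 18 and 20 back to 22: the C5=C6 alkene is made intermolecularly and the ring is closed at the ester. Z-selective cross-metathesis of 18 with an excess of hex-5-enoic acid 20 should give 11-O-(tert-butyldimethylsilyl)-15-O-(triethylsilyl)prostaglandin E2 F5. AcOH/THF/H2O then frees the C15 hydroxyl to give 11-O-(tert-butyldimethylsilyl)prostaglandin E2 F6. Shiina macrolactonisation of F6 (2-methyl-6-nitrobenzoic anhydride, DMAP, CH2Cl2, high dilution, rt) closes the 1,15-lactone and returns the route at 22.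

**Further compounds**

F1 | step 8 | (2R,3R)-1-allyl-3-(tert-butyldimethylsilyloxy)-5-oxo-2-[(1E,3S)-3-(triethylsilyloxy)oct-1-enyl]cyclopentane-1-carboxylic acid (C1 epimers) | CCCCC[C@H](O[Si](CC)(CC)CC)/C=C/[C@H]1[C@H](O[Si](C)(C)C(C)(C)C)CC(=O)C1(CC=C)C(=O)O
F2 | step 7 | (4R,5S)-4-(tert-butyldimethylsilyloxy)-5-[(1E,3S)-3-(triethylsilyloxy)oct-1-enyl]oxolan-2-one | O=C1C[C@@H](O[Si](C)(C)C(C)(C)C)[C@H](/C=C/[C@@H](O[Si](CC)(CC)CC)CCCCC)O1
F3 | step 7 | tert-butyl (5R,6S,7E,9S)-2-allyl-5-(tert-butyldimethylsilyloxy)-6-hydroxy-3-oxo-9-(triethylsilyloxy)tetradec-7-enoate (C2 epimers, open form of the lactol) | C=CCC(C(=O)OC(C)(C)C)C(=O)C[C@@H](O[Si](C)(C)C(C)(C)C)[C@@H](O)/C=C/[C@@H](O[Si](CC)(CC)CC)CCCCC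
F4 | step 7 | (5R,6S,7E,9S)-2-allyl-5-(tert-butyldimethylsilyloxy)-6-hydroxy-9-(triethylsilyloxy)tetradeca-1,7-diene-1,3-dione (acylketene, not isolated) | C=CCC(=C=O)C(=O)C[C@@H](O[Si](C)(C)C(C)(C)C)[C@@H](O)/C=C/[C@@H](O[Si](CC)(CC)CC)CCCCC
F5 | step 11 | 11-O-(tert-butyldimethylsilyl)-15-O-(triethylsilyl)prostaglandin E2 | CCCCC[C@H](O[Si](CC)(CC)CC)/C=C/[C@H]1[C@H](O[Si](C)(C)C(C)(C)C)CC(=O)[C@@H]1C/C=C\CCCC(=O)O
F6 | step 11 | 11-O-(tert-butyldimethylsilyl)prostaglandin E2 | CCCCC[C@H](O)/C=C/[C@H]1[C@H](O[Si](C)(C)C(C)(C)C)CC(=O)[C@@H]1C/C=C\CCCC(=O)O
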